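**Strategy.** The target is cut at the C2=C3 double bond of its (Z)-2-(acyloxymethyl)but-2-enoate unit, whose C4 methyl lies cis to the C1 ester carbonyl; the 3,4,5-trimethoxyphenyl ring and the (S)-allylic stereocentre are carried through as spectators. A Still–Gennari olefination with acetaldehyde forms this bond and sets the contra-thermodynamic (Z) geometry in one operation under kinetic control. Its precursor is the (S)-1-(3,4,5-trimethoxyphenyl)allyl ester of a 2-[bis(2,2,2-trifluoroethoxy)phosphoryl]propanoic acid that carries a silyl-protected 3-hydroxyl. A triisopropylsilyl ether is used because it enters from a commercial chloromethyl ether and leaves with fluoride, so no oxidant meets the electron-rich aryl allyl ester. Desilylation and tigloylation finish the route.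

Key step: step 6

Remark on step 2: in a 1-arylallyl alcohol the aryl group takes the place of the alkyl group of an alkyl vinyl carbinol, so the L-(+)-tartrate catalyst is assumed to epoxidise the (R)-alcohol and leave the (S)-alcohol.

Remark on reagents: (triisopropylsiloxy)methyl chloride, tigloyl chloride and methyl bis(2,2,2-trifluoroethyl)phosphonoacetate are taken as purchased.

**Step 1**
Reactants: 1 3,4,5-trimethoxybenzaldehyde; 2 vinylmagnesium bromide
Product: 4 rac-1-(3,4,5-trimethoxyphenyl)prop-2-en-1-ol, via bromomagnesium alkoxide 3 (not isolated)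
Conditions: CH2=CHMgBr (1.2 equiv), THF, 0 °C; then aq. NH4Cl
Reagents that add atoms: vinylmagnesium bromide, C=C[Mg]Br
Why: Grignard 1,2-addition to an unhindered aryl aldehyde is fast at 0 °C and should give the carbinol as the racemate, which step 2 resolves.

**Step 2**
Reactants: 4 rac-1-(3,4,5-trimethoxyphenyl)prop-2-en-1-ol
Product: 5 (S)-1-(3,4,5-trimethoxyphenyl)prop-2-en-1-ol
Conditions: Ti(OiPr)4 (0.2 equiv), L-(+)-diisopropyl tartrate (0.24 equiv), t-BuOOH (0.6 equiv), 4 Å molecular sieves, CH2Cl2, −20 °C
Reagents that add atoms: none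
Why: Sharpless kinetic resolution, in which the titanium tartrate catalyst should epoxidise the (R)-carbinol much faster than the (S)-carbinol, so that a little more than half an equivalent of oxidant leaves the (S)-alcohol, separable from the polar epoxy alcohol; the stereocentre is selected here, not created.

**Step 3**
Reactants: 6 methyl bis(2,2,2-trifluoroethyl)phosphonoacetate
Product: 8 2-[bis(2,2,2-trifluoroethoxy)phosphoryl]acetic acid, via lithium carboxylate 7 (not isolated)
Conditions: LiOH·H2O (1.05 equiv), THF/H2O, 0 °C; then 1 M HCl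
Reagents that add atoms: lithium hydroxide, [Li+].[OH-]
Why: Saponification, in which one equivalent of hydroxide at 0 °C should attack the activated methyl carboxylate in preference to phosphorus, and mild acidification frees the acid with both trifluoroethyl phosphonate esters in place.

**Step 4**
Reactants: 5 (S)-1-(3,4,5-trimethoxyphenyl)prop-2-en-1-ol; 8 2-[bis(2,2,2-trifluoroethoxy)phosphoryl]acetic acid
Product: 10 (S)-1-(3,4,5-trimethoxyphenyl)allyl 2-[bis(2,2,2-trifluoroethoxy)phosphoryl]acetate, via O-acylisourea 9 (not isolated)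
Conditions: DCC (1.1 equiv), DMAP (0.1 equiv), CH2Cl2, 0 °C → rt
Reagents that add atoms: none
Why: Steglich esterification, in which the carbodiimide-activated α-phosphono acid acylates the secondary alcohol at oxygen under near-neutral conditions that do not ionise the benzylic allylic C–O bond, so the (S) configuration is retained.

**Step 5**
Reactants: 10 (S)-1-(3,4,5-trimethoxyphenyl)allyl 2-[bis(2,2,2-trifluoroethoxy)phosphoryl]acetate; 11 (triisopropylsiloxy)methyl chloride
Product: 13 (S)-1-(3,4,5-trimethoxyphenyl)allyl 2-[bis(2,2,2-trifluoroethoxy)phosphoryl]-3-[(triisopropylsilyl)oxy]propanoate (mixture of epimers at C2), via sodium phosphonate enolate 12 (not isolated)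
Conditions: NaH (1.0 equiv), THF, 0 °C; then added to iPr3SiOCH2Cl (1.5 equiv), NaI (cat.), THF, 0 °C → rt
Reagents that add atoms: (triisopropylsiloxy)methyl chloride, ClCO[Si](C(C)C)(C(C)C)C(C)C
Why: Enolate C-alkylation of a stabilised phosphonoacetate carbanion with an α-halo ether, which is reactive enough for this weakly nucleophilic anion, while inverse addition to excess electrophile limits double alkylation and loss of silanolate; the new C2 centre forms as both epimers, which does not matter because C2 becomes sp2 in step 6.

**Step 6**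
Reactants: 13 (S)-1-(3,4,5-trimethoxyphenyl)allyl 2-[bis(2,2,2-trifluoroethoxy)phosphoryl]-3-[(triisopropylsilyl)oxy]propanoate; 14 acetaldehyde
Product: 16 (S)-1-(3,4,5-trimethoxyphenyl)allyl (Z)-2-{[(triisopropylsilyl)oxy]methyl}but-2-enoate, via potassium phosphonate carbanion 15 (not isolated)
Conditions: KN(SiMe3)2 (1.0 equiv), 18-crown-6 (5 equiv), THF, −78 °C; then MeCHO (5 equiv), −78 °C; aq. NH4Cl
Reagents that add atoms: acetaldehyde, CC=O
Why: Still–Gennari variant of the Horner–Wadsworth–Emmons olefination: KN(SiMe3)2 removes the acidic C2–H so that both C2 epimers converge on the crown-ether-separated potassium carbanion 15, which adds to acetaldehyde and collapses through an oxaphosphetane with loss of bis(trifluoroethyl) phosphate. The closest known reaction type is the (Z)-selective olefination of aliphatic aldehydes with α-substituted bis(trifluoroethyl) phosphonoacetates, which places the aldehyde substituent cis to the ester. No ring is closed and no stereocentre is created; the C2=C3 bond is the only skeletal bond formed. The step needs (Z) over (E) selectivity, which the electron-poor trifluoroethoxy groups secure by making elimination from the first-formed adduct faster than its reversal, helped by the dissociated potassium counter-ion and −78 °C. Chemoselectivity rests on the acidity of C2–H, which consumes the single equivalent of base, so the benzylic allylic C–H of the (S) centre and the ester are left alone. The doubly stabilised carbanion should also be too weak a base to expel the β-silyloxy group at this temperature before excess aldehyde traps it.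

**Step 7**
Reactants: 16 (S)-1-(3,4,5-trimethoxyphenyl)allyl (Z)-2-{[(triisopropylsilyl)oxy]methyl}but-2-enoate
Product: 17 (S)-1-(3,4,5-trimethoxyphenyl)allyl (Z)-2-(hydroxymethyl)but-2-enoate
Conditions: HF·pyridine, pyridine, THF, 0 °C → rt
Reagents that add atoms: none
Why: Fluoride-mediated cleavage of a primary silyl ether, driven by the strong Si–F bond and buffered by excess pyridine, uses neither base nor oxidant, so the (Z)-enoate, the ionisable 1-arylallyl ester and its (S) centre should persist.

**Step 8**
Reactants: 17 (S)-1-(3,4,5-trimethoxyphenyl)allyl (Z)-2-(hydroxymethyl)but-2-enoate; 18 tigloyl chloride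
Product: 19 (S)-1-(3,4,5-trimethoxyphenyl)allyl (Z)-2-({[(E)-2-methylbut-2-enoyl]oxy}methyl)but-2-enoate
Conditions: 2,6-lutidine, CH2Cl2, 0 °C → rt
Reagents that add atoms: tigloyl chloride, C/C=C(\C)C(Cl)=O
Why: O-Acylation of a primary alcohol with an acid chloride (nucleophilic acyl substitution), in which the hindered base 2,6-lutidine only takes up HCl, so neither addition–elimination at C3 of the 2-(acyloxymethyl)enoate nor isomerisation of the (Z)-alkene or the (E)-tigloyl unit is expected.

**Compound list**
1 | 3,4,5-trimethoxybenzaldehyde | COc1cc(C=O)cc(OC)c1OC | starting material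
2 | vinylmagnesium bromide | C=C[Mg]Br | starting material
3 | bromomagnesium 1-(3,4,5-trimethoxyphenyl)prop-2-en-1-olate (racemic) | C=CC(O[Mg]Br)c1cc(OC)c(OC)c(OC)c1 | intermediate (not isolated)
4 | rac-1-(3,4,5-trimethoxyphenyl)prop-2-en-1-ol | C=CC(O)c1cc(OC)c(OC)c(OC)c1 | intermediate
5 | (S)-1-(3,4,5-trimethoxyphenyl)prop-2-en-1-ol | C=C[C@H](O)c1cc(OC)c(OC)c(OC)c1 | intermediate
6 | methyl bis(2,2,2-trifluoroethyl)phosphonoacetate | COC(=O)CP(=O)(OCC(F)(F)F)OCC(F)(F)F | starting material
7 | lithium 2-[bis(2,2,2-trifluoroethoxy)phosphoryl]acetate | [Li+].[O-]C(=O)CP(=O)(OCC(F)(F)F)OCC(F)(F)F | intermediate (not isolated)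
8 | 2-[bis(2,2,2-trifluoroethoxy)phosphoryl]acetic acid | OC(=O)CP(=O)(OCC(F)(F)F)OCC(F)(F)F | intermediate
9 | O-acylisourea of acid 8 with DCC | O=C(CP(=O)(OCC(F)(F)F)OCC(F)(F)F)OC(=NC1CCCCC1)NC1CCCCC1 | intermediate (not isolated)
10 | (S)-1-(3,4,5-trimethoxyphenyl)allyl 2-[bis(2,2,2-trifluoroethoxy)phosphoryl]acetate | C=C[C@H](OC(=O)CP(=O)(OCC(F)(F)F)OCC(F)(F)F)c1cc(OC)c(OC)c(OC)c1 | intermediate
11 | (triisopropylsiloxy)methyl chloride | ClCO[Si](C(C)C)(C(C)C)C(C)C | starting material
12 | sodium enolate of phosphonoacetate 10 | [Na+].C=C[C@H](OC(=O)[CH-]P(=O)(OCC(F)(F)F)OCC(F)(F)F)c1cc(OC)c(OC)c(OC)c1 | intermediate (not isolated)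
13 | (S)-1-(3,4,5-trimethoxyphenyl)allyl 2-[bis(2,2,2-trifluoroethoxy)phosphoryl]-3-[(triisopropylsilyl)oxy]propanoate (both C2 epimers) | C=C[C@H](OC(=O)C(CO[Si](C(C)C)(C(C)C)C(C)C)P(=O)(OCC(F)(F)F)OCC(F)(F)F)c1cc(OC)c(OC)c(OC)c1 | intermediate
14 | acetaldehyde | CC=O | starting material
15 | potassium carbanion of phosphonate 13 | [K+].C=C[C@H](OC(=O)[C-](CO[Si](C(C)C)(C(C)C)C(C)C)P(=O)(OCC(F)(F)F)OCC(F)(F)F)c1cc(OC)c(OC)c(OC)c1 | intermediate (not isolated)
16 | (S)-1-(3,4,5-trimethoxyphenyl)allyl (Z)-2-{[(triisopropylsilyl)oxy]methyl}but-2-enoate | C=C[C@H](OC(=O)/C(=C\C)CO[Si](C(C)C)(C(C)C)C(C)C)c1cc(OC)c(OC)c(OC)c1 | intermediate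
17 | (S)-1-(3,4,5-trimethoxyphenyl)allyl (Z)-2-(hydroxymethyl)but-2-enoate | C=C[C@H](OC(=O)/C(=C\C)CO)c1cc(OC)c(OC)c(OC)c1 | intermediate
18 | tigloyl chloride, (E)-2-methylbut-2-enoyl chloride | C/C=C(\C)C(Cl)=O | starting material
19 | (S)-1-(3,4,5-trimethoxyphenyl)allyl (Z)-2-({[(E)-2-methylbut-2-enoyl]oxy}methyl)but-2-enoate | C=C[C@H](OC(=O)/C(=C\C)COC(=O)/C(C)=C/C)c1cc(OC)c(OC)c(OC)c1 | target

**Step count.** Total: 8 steps. Longest linear sequence: 7 steps (1, 2, 4, 5, 6, 7, 8) from 3,4,5-trimethoxybenzaldehyde; step 3 is a one-step side branch.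

**Steps most likely to fail**

Step 5. The fluorinated phosphonate anion is a weak nucleophile, so C-alkylation may be slow or give way to O-alkylation of the enolate. The alkylated product may also be deprotonated in the flask and lose silanolate. The fallback forms the C–P bond instead of the C–C bond; it sets out from alcohol 5 and comes back at 13. Commercial methyl 3-hydroxypropanoate is silylated (iPr3SiCl, imidazole, DMF) to methyl 3-[(triisopropylsilyl)oxy]propanoate F1. Saponification (LiOH, THF/H2O) gives 3-[(triisopropylsilyl)oxy]propanoic acid F2. Coupling with 5 (DCC, DMAP, CH2Cl2) gives (S)-1-(3,4,5-trimethoxyphenyl)allyl 3-[(triisopropylsilyl)oxy]propanoate F3. Its lithium enolate (LiN(iPr)2, 2.2 equiv, THF, −78 °C) is phosphorylated with bis(2,2,2-trifluoroethyl) phosphorochloridate. The second equivalent of base holds the product as its stabilised anion until the cold quench, which should deliver 13.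

Step 6. The (Z) selectivity may erode, the carbanion may undergo β-elimination of silanolate, or the aldehyde may self-condense under the base. The fallback sets the geometry in a vinyl iodide instead of an olefination; it sets out from alcohol 5 and comes back at 16. Commercial (E)-crotonaldehyde is α-iodinated (I2, K2CO3, DMAP cat., THF/H2O) to (Z)-2-iodobut-2-enal F4. Reduction (NaBH4, MeOH, 0 °C) gives (Z)-2-iodobut-2-en-1-ol F5. Silylation (iPr3SiCl, imidazole) gives {[(Z)-2-iodobut-2-en-1-yl]oxy}triisopropylsilane F6. Iodine–lithium exchange (t-BuLi, Et2O, −78 °C) and trapping with CO2 proceed with retention at the alkene and give (Z)-2-{[(triisopropylsilyl)oxy]methyl}but-2-enoic acid F7. This acid is coupled with 5 through its 2,4,6-trichlorobenzoyl mixed anhydride (Yamaguchi esterification: 2,4,6-trichlorobenzoyl chloride, Et3N, then 5 and a little DMAP, toluene), with short contact time to protect the (Z) geometry.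

Step 2. The rate difference between the enantiomers may be too small for this slow terminal alkene, or the Lewis-acidic titanium may ionise the electron-rich benzylic alcohol and lower the enantiomeric purity. The fallback is an enzymatic acylative resolution; it sets out from racemic alcohol 4 and comes back at 5. Immobilised lipase B of Candida antarctica (Novozym 435) with vinyl acetate in methyl tert-butyl ether at rt should acylate the (R)-alcohol to (R)-1-(3,4,5-trimethoxyphenyl)allyl acetate F8 and leave the (S)-alcohol 5, which is separated by chromatography.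

**Further compounds**
F1 | step 5 | methyl 3-[(triisopropylsilyl)oxy]propanoate | COC(=O)CCO[Si](C(C)C)(C(C)C)C(C)C
F2 | step 5 | 3-[(triisopropylsilyl)oxy]propanoic acid | OC(=O)CCO[Si](C(C)C)(C(C)C)C(C)C
F3 | step 5 | (S)-1-(3,4,5-trimethoxyphenyl)allyl 3-[(triisopropylsilyl)oxy]propanoate | C=C[C@H](OC(=O)CCO[Si](C(C)C)(C(C)C)C(C)C)c1cc(OC)c(OC)c(OC)c1
F4 | step 6 | (Z)-2-iodobut-2-enal | C/C=C(\I)C=O
F5 | step 6 | (Z)-2-iodobut-2-en-1-ol | C/C=C(\I)CO
F6 | step 6 | {[(Z)-2-iodobut-2-en-1-yl]oxy}triisopropylsilane | C/C=C(\I)CO[Si](C(C)C)(C(C)C)C(C)C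
F7 | step 6 | (Z)-2-{[(triisopropylsilyl)oxy]methyl}but-2-enoic acid | C/C=C(\C(=O)O)CO[Si](C(C)C)(C(C)C)C(C)C
F8 | step 2 | (R)-1-(3,4,5-trimethoxyphenyl)allyl acetate | C=C[C@@H](OC(C)=O)c1cc(OC)c(OC)c(OC)c1
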